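Each target holds one substrate and one coupling partner, so the partner charged must equal the partner left, plus the partner in target, plus any partner gone another way.

| flask | substrate | coupling partner | initiator | temperature | remark | time |
|---|---|---|---|---|---|---|
| south-east | 0.16 M | 1.8 equiv | 0.53 mol% | 0 °C | run made earlier |  |
| west | 0.16 M | 1.8 equiv | 1.7 mol% | 15 °C | run made earlier |  |
| north-west | 0.14 M | 1.8 equiv | 2.5 mol% | 0 °C | run made earlier |  |
| violet | 0.050 M | 1.80 equiv | 2.5 mol% | 5 °C |  | 25 min |
| blue | 0.16 M | 1.80 equiv | 2.5 mol% | 25 °C |  | 25 min |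
| red | 0.080 M | 1.80 equiv | 2.5 mol% | 25 °C |  | 25 min |
| ochre | 0.25 M | 1.20 equiv | 2.5 mol% | 25 °C |  | 25 min |
| teal | 0.10 M | 1.80 equiv | 2.5 mol% | 25 °C |  | 25 min |
| amber | 0.10 M | 1.80 equiv | 0.6 mol% | 25 °C |  | 25 min |

| run | time / min | target / % | substrate / % |
|---|---|---|---|
| south-east | 6.00 | 7 | 92 |
| south-east | 15.0 | 22 | 79 |
| south-east | 30.0 | 37 | 61 |
| south-east | 40.0 | 46 | 54 |
| south-east | 80.0 | 66 | 27 |
| west | 3.00 | 26 | 74 |
| west | 10.0 | 63 | 31 |
| west | 20.0 | 81 | 17 |
| west | 30.0 | 83 | 12 |
| west | 40.0 | 84 | 6 |
| north-west | 6.00 | 18 | 84 |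
| north-west | 15.0 | 41 | 60 |
| north-west | 30.0 | 61 | 33 |
| north-west | 40.0 | 72 | 24 |
| north-west | 80.0 | 90 | 5 |

(readings scatter by 1.5 percentage points)



- ranking by amount of target, in percent of the substrate charged, from high to low, at 25 min (violet / blue / red / ochre / teal / amber)
- the amount of target, in percent of the substrate charged of the flask you put first, at 25 min
- the amount of target, in percent of the substrate charged of the flask you put last, at 25 min

I applied that balance to the west run. Between 20.0 min and 40.0 min the readings of the west run fell by 11 percentage points for substrate but rose by 3 points for target, which is less. I read this as a stop set by the partner, and the last reading gave 0.467 as the partner yield, the target standing per partner charged.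

Carrying that yield over from 15 °C to 25 °C, I estimated a ceiling of 84.0% for blue and of 56.0% for ochre, lower on its smaller charge of partner. At 30.0 min the north-west run, with more initiator per litre at the same temperature, held 61% of target against 37% in the south-east run, though its substrate also differed, 0.14 M against 0.16 M. So, of the flasks charged with 1.80 equiv of partner, I put blue first, with the most initiator per litre, and I put amber last, with the least initiator per litre of all the flasks.

The forecast gave ochre > blue > violet > teal > red > amber, with 67% first and 28% last, holding that “the initiator is dying”.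

The flasks gave blue > teal > red > ochre > violet > amber, with 74.5% in blue, 55.5% in ochre and 40.6% in amber.

    initiator → 2 initiating radical (k = 2.40 × 10⁻⁵ s⁻¹, Ea = 91.0 kJ mol⁻¹)
    substrate + initiating radical → capped initiator + first chain carrier (k = 3.30 × 10⁵ M⁻¹ s⁻¹, Ea = 28.0 kJ mol⁻¹)
    coupling partner + first chain carrier → target + second chain carrier (k = 17000 M⁻¹ s⁻¹, Ea = 22.0 kJ mol⁻¹)
    substrate + second chain carrier → by-product + first chain carrier (k = 1.60 × 10⁵ M⁻¹ s⁻¹, Ea = 23.0 kJ mol⁻¹)
    2 first chain carrier → ended chains A (k = 1.20 × 10⁶ M⁻¹ s⁻¹, Ea = 22.0 kJ mol⁻¹)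
    2 second chain carrier → ended chains B (k = 5.90 × 10⁷ M⁻¹ s⁻¹, Ea = 17.0 kJ mol⁻¹)
    coupling partner → decomposed reagent (k = 0.00430 s⁻¹, Ea = 88.0 kJ mol⁻¹)
    substrate + target → side product (k = 0.00140 M⁻¹ s⁻¹, Ea = 51.0 kJ mol⁻¹)
    (constants at 25 °C)

In blue at 25.0 min, the coupling partner, here the limiting reagent despite its excess, stood at 0% beside 0.161 M of decomposed reagent, while 96% of the initiator remained. Blue's yield at that time was 0.414, lower than the 0.467 read in the west run. For the neighbouring flask, blue with 0.720 equiv of partner, the west yield gives 33.6% of target. That flask gave 30.5% of target, with 56.6% of the substrate remaining.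

(Readings and results stem from a simulated flask on assumed constants; scatter was added.)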